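**Retrosynthetic overview**

1. Ring A of the isoflavone carries oxygen on C5, C7 and C8a (alternate carbons), with the C4 carbonyl attached at C4a between two of them. This is an acylphloroglucinol, the pattern a linear tetraketide gives on C-acylative folding, so ring A is made by forming C4a–C5 from a 3,5,7-triketo ester.
2. Ring C is closed last: one carbon (C2) is inserted between the benzylic carbon (C3) and one of two equivalent ortho phenols (O1) of the deoxybenzoin, then the MOM group is removed.
3. The triketo ester comes from one C–C bond between the acyl carbon of a chromen-8-ylacetic Weinreb amide (future C4) and the terminal carbanion of the methyl 3,5-dioxohexanoate trianion.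
4. Ring D (the pyran) comes from an aryl 1,1-dimethylpropargyl ether by Claisen rearrangement and electrocyclisation; the two phenols of 2,4-dihydroxyphenylacetic acid are told apart by lactonisation.
5. Ring order: B (bought) → D → A → C.

Key step: step 7

Assumption: methyl 3,5-dioxohexanoate is taken as purchasable.
Remark: the target has no stereocentre, so no SMILES carries a stereodescriptor; the enaminone double bonds are drawn without geometry because it is lost on ring closure.
Remark: the acyl donor for the polyanion is the N-methoxy-N-methylamide, not a methyl arylacetate. It cannot relactonise onto the neighbouring phenol as easily, its benzylic protons are less acidic, and its tetrahedral adduct is held until the quench.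

**Route**

Step 1
Reactants: 1 2,4-dihydroxyphenylacetic acid
Product: 2 6-hydroxy-1-benzofuran-2(3H)-one
Conditions: TsOH·H2O (cat.), PhMe, reflux, Dean–Stark
Reagents that add atoms: none
Why: Acid-catalysed (Fischer-type) lactonisation, in which only the ortho hydroxyl can reach the carboxyl group (five-membered ring), so the two phenols are differentiated and the para hydroxyl is left free.

Step 2
Reactants: 2 6-hydroxy-1-benzofuran-2(3H)-one
Product: 3 6-(methoxymethoxy)-1-benzofuran-2(3H)-one
Conditions: MOMCl, iPr2NEt, CH2Cl2, 0 °C → rt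
Reagents that add atoms: chloromethyl methyl ether, COCCl
Why: Williamson-type O-alkylation of the one free phenol by the very reactive α-chloro ether; the trialkylamine is too weak to enolise the lactone to a useful extent, so the ring that masks the other phenol should stay closed.

Step 3
Reactants: 3 6-(methoxymethoxy)-1-benzofuran-2(3H)-one
Product: 4 2-[2-hydroxy-4-(methoxymethoxy)phenyl]-N-methoxy-N-methylacetamide
Conditions: MeNH(OMe)·HCl, AlMe3, CH2Cl2, 0 °C → rt; cold 1 M HCl work-up
Reagents that add atoms: N,O-dimethylhydroxylamine hydrochloride, CNOC.Cl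
Why: Weinreb aminolysis of an activated aryl lactone by the aluminium amide, which frees the 2-hydroxyl needed for ring D and installs the acyl donor in one operation.

Step 4
Reactants: 4 2-[2-hydroxy-4-(methoxymethoxy)phenyl]-N-methoxy-N-methylacetamide; 5 3-chloro-3-methylbut-1-yne
Product: 6 N-methoxy-2-[4-(methoxymethoxy)-2-(2-methylbut-3-yn-2-yloxy)phenyl]-N-methylacetamide
Conditions: DBU, CuCl2·2H2O (cat.), MeCN, 0 °C → rt
Reagents that add atoms: none
Why: Copper-catalysed propargylic etherification of a phenol with a tertiary propargylic chloride, a standard way to aryl 1,1-dimethylpropargyl ethers, to which the amide and the MOM ether are inert.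

Step 5
Reactants: 6 N-methoxy-2-[4-(methoxymethoxy)-2-(2-methylbut-3-yn-2-yloxy)phenyl]-N-methylacetamide
Product: 8 N-methoxy-2-[5-(methoxymethoxy)-2,2-dimethyl-2H-chromen-8-yl]-N-methylacetamide, via ortho-allenylphenol 7 (not isolated)
Conditions: o-xylene, 145 °C
Reagents that add atoms: none
Why: Aryl propargyl ether Claisen rearrangement, in which the [3,3] shift can end productively only on the free ortho carbon between the two oxygens (the other ortho carbon carries the side chain), giving allenylphenol 7, which closes ring D by [1,5]-hydrogen shift and 6π oxa-electrocyclisation.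

Step 6
Reactants: 8 N-methoxy-2-[5-(methoxymethoxy)-2,2-dimethyl-2H-chromen-8-yl]-N-methylacetamide; 9 methyl 3,5-dioxohexanoate
Product: 11 methyl 8-[5-(methoxymethoxy)-2,2-dimethyl-2H-chromen-8-yl]-3,5,7-trioxooctanoate, via trilithium trianion 10 (not isolated)
Conditions: 9 (slight excess), LiN(iPr)2 (LDA, 3.1 equiv per 9), THF, −78 → 0 °C; then 8, −78 → −20 °C; AcOH, −78 °C
Reagents that add atoms: none
Why: Acylation of a β,δ-diketo ester polyanion at its terminal, last-formed and most nucleophilic carbanion by a Weinreb amide, whose chelated tetrahedral adduct survives until the acidic quench so that the acidic product never meets the polyanion; 11 is carried on crude because triketo esters of this kind cyclise on silica.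

Step 7
Reactants: 11 methyl 8-[5-(methoxymethoxy)-2,2-dimethyl-2H-chromen-8-yl]-3,5,7-trioxooctanoate
Product: 13 2-[5-(methoxymethoxy)-2,2-dimethyl-2H-chromen-8-yl]-1-(2,4,6-trihydroxyphenyl)ethanone, via acylcyclohexanetrione 12 (not isolated)
Conditions: Mg(OMe)2, MeOH, rt → 65 °C; cold 0.5 M HCl work-up
Reagents that add atoms: none
Why: Mg(OMe)2 turns the C5–C6–C7 diketone unit, the most acidic part of the chain, into a magnesium enolate whose metal can also bind the C3 and ester oxygens, so the chain folds with C6 over C1; C6 adds to the ester carbonyl, methoxide leaves (this is the C4a–C5 bond of the target) and acyltrione 12 enolises to aromatic ring A. This is the known biomimetic Claisen (Dieckmann-type) cyclisation of 3,5,7-triketo esters to acylphloroglucinols, applied here to an 8-aryl substrate. Ring A closes in a 6-exo-trig mode, the enolate carbon attacking an ester C=O that lies outside the new ring, and no stereocentre is created. The step needs C-acylation (C6 onto C1) to win over the aldol closures C2 onto C7 (resorcylate) and C8 onto C3, and over O-acylation to a 4-hydroxy-2-pyrone. C7 lies between the acidic C6 and the benzylic C8 and should therefore sit as a chelated enolate oxygen, a poor aldol acceptor, whereas the ester is kept from saponification by the anhydrous methoxide medium and is activated by the metal; C8 could react only as a dienolate dianion, which methoxide should not form. A pyrone formed by O-acylation is reopened by methoxide under the same conditions, while formation of the phenoxide of 13 is irreversible, so material should drain into the Claisen product.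

Step 8
Reactants: 13 2-[5-(methoxymethoxy)-2,2-dimethyl-2H-chromen-8-yl]-1-(2,4,6-trihydroxyphenyl)ethanone
Product: 15 5,7-dihydroxy-3-[5-(methoxymethoxy)-2,2-dimethyl-2H-chromen-8-yl]-4H-chromen-4-one, via enaminone 14 (not isolated)
Conditions: Me2NCH(OMe)2 (1.5 equiv), THF, 60 °C
Reagents that add atoms: N,N-dimethylformamide dimethyl acetal, COC(OC)N(C)C
Why: Aminomethylenation of the doubly activated benzylic methylene gives enaminone 14, and an ortho phenol then adds to its β-carbon in a 6-endo-trig addition–elimination that expels dimethylamine and closes ring C; the two ortho phenols are equivalent, so only one isoflavone can form, and the moderate temperature and near-stoichiometric acetal are meant to limit O-methylation.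

Step 9
Reactants: 15 5,7-dihydroxy-3-[5-(methoxymethoxy)-2,2-dimethyl-2H-chromen-8-yl]-4H-chromen-4-one
Product: 16 sophoraisoflavone A, 5,7-dihydroxy-3-(5-hydroxy-2,2-dimethyl-2H-chromen-8-yl)-4H-chromen-4-one
Conditions: 1 M HCl, MeOH–THF, 45 °C
Reagents that add atoms: none
Why: Acid-catalysed acetal exchange removes the aryl MOM ether, and the chromone, the hydrogen-bonded 5-OH and the 2,2-dimethylchromene (reversible protonation only) should tolerate dilute acid at this temperature.

**Compound list**

1 | 2,4-dihydroxyphenylacetic acid | OC(=O)Cc1ccc(O)cc1O | starting material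
2 | 6-hydroxy-1-benzofuran-2(3H)-one | O=C1Cc2ccc(O)cc2O1 | intermediate
3 | 6-(methoxymethoxy)-1-benzofuran-2(3H)-one | COCOc1ccc2CC(=O)Oc2c1 | intermediate
4 | 2-[2-hydroxy-4-(methoxymethoxy)phenyl]-N-methoxy-N-methylacetamide | CON(C)C(=O)Cc1ccc(OCOC)cc1O | intermediate
5 | 3-chloro-3-methylbut-1-yne | CC(C)(Cl)C#C | starting material
6 | N-methoxy-2-[4-(methoxymethoxy)-2-(2-methylbut-3-yn-2-yloxy)phenyl]-N-methylacetamide | CON(C)C(=O)Cc1ccc(OCOC)cc1OC(C)(C)C#C | intermediate
7 | 2-[2-hydroxy-4-(methoxymethoxy)-3-(3-methylbuta-1,2-dien-1-yl)phenyl]-N-methoxy-N-methylacetamide (ortho-allenylphenol, not isolated) | CON(C)C(=O)Cc1ccc(OCOC)c(C=C=C(C)C)c1O | intermediate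
8 | N-methoxy-2-[5-(methoxymethoxy)-2,2-dimethyl-2H-chromen-8-yl]-N-methylacetamide | CON(C)C(=O)Cc1ccc(OCOC)c2C=CC(C)(C)Oc12 | intermediate
9 | methyl 3,5-dioxohexanoate | COC(=O)CC(=O)CC(C)=O | starting material
10 | trilithium trianion of methyl 3,5-dioxohexanoate (not isolated) | [Li+].[Li+].[Li+].COC(=O)[CH-]C(=O)[CH-]C(=O)[CH2-] | intermediate
11 | methyl 8-[5-(methoxymethoxy)-2,2-dimethyl-2H-chromen-8-yl]-3,5,7-trioxooctanoate | COC(=O)CC(=O)CC(=O)CC(=O)Cc1ccc(OCOC)c2C=CC(C)(C)Oc12 | intermediate
12 | 2-{[5-(methoxymethoxy)-2,2-dimethyl-2H-chromen-8-yl]acetyl}cyclohexane-1,3,5-trione (not isolated) | O=C(Cc1ccc(OCOC)c2C=CC(C)(C)Oc12)C1C(=O)CC(=O)CC1=O | intermediate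
13 | 2-[5-(methoxymethoxy)-2,2-dimethyl-2H-chromen-8-yl]-1-(2,4,6-trihydroxyphenyl)ethanone | O=C(Cc1ccc(OCOC)c2C=CC(C)(C)Oc12)c1c(O)cc(O)cc1O | intermediate
14 | 3-(dimethylamino)-2-[5-(methoxymethoxy)-2,2-dimethyl-2H-chromen-8-yl]-1-(2,4,6-trihydroxyphenyl)prop-2-en-1-one (enaminone, not isolated) | CN(C)C=C(C(=O)c1c(O)cc(O)cc1O)c1ccc(OCOC)c2C=CC(C)(C)Oc12 | intermediate
15 | 5,7-dihydroxy-3-[5-(methoxymethoxy)-2,2-dimethyl-2H-chromen-8-yl]-4H-chromen-4-one | COCOc1ccc(-c2coc3cc(O)cc(O)c3c2=O)c2OC(C)(C)C=Cc12 | intermediate
16 | sophoraisoflavone A, 5,7-dihydroxy-3-(5-hydroxy-2,2-dimethyl-2H-chromen-8-yl)-4H-chromen-4-one | CC1(C)C=Cc2c(O)ccc(-c3coc4cc(O)cc(O)c4c3=O)c2O1 | target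

**Totals**

Total step count: 9. Longest linear sequence: 9 steps (1 → 16).

**Steps most likely to fail**

Step 6. The strongly basic trianion 10 may take a proton from the benzylic methylene of 8 instead of adding to its carbonyl, and the free triketo ester may cyclise prematurely during work-up. The fallback sets out from 8 and uses a less basic nucleophile that delivers the chain in masked, storable form. Commercial 4-hydroxy-6-methyl-2H-pyran-2-one is doubly deprotonated (LiN(iPr)2, THF, −78 °C) to its dilithium dianion F1. The 6-methylene carbon of F1 is acylated by 8 to give 4-hydroxy-6-{3-[5-(methoxymethoxy)-2,2-dimethyl-2H-chromen-8-yl]-2-oxopropyl}-2H-pyran-2-one F2. Mg(OMe)2 in methanol then opens the lactone of F2 by methoxide attack at its carbonyl, which generates 11 in the flask as its magnesium enolate. The route is rejoined at 11, which goes on to 13 under the conditions of step 7.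

Step 7. Aldol closure (C2 onto C7) or pyrone formation may outrun the C-acylation, so that the chain aromatises to a resorcylate instead of the acylphloroglucinol. The fallback sets out from 8 and takes ring A from phloroglucinol instead of folding it. Phloroglucinol is converted (MOMCl, NaH, DMF) into 1,3,5-tris(methoxymethoxy)benzene F3. F3 is lithiated between two MOM groups (n-BuLi, THF, 0 °C) to 2,4,6-tris(methoxymethoxy)phenyllithium F4. F4 adds to Weinreb amide 8 to give 2-[5-(methoxymethoxy)-2,2-dimethyl-2H-chromen-8-yl]-1-[2,4,6-tris(methoxymethoxy)phenyl]ethanone F5. Me2NCH(OMe)2 (PhMe, 90 °C) converts F5 into 3-(dimethylamino)-2-[5-(methoxymethoxy)-2,2-dimethyl-2H-chromen-8-yl]-1-[2,4,6-tris(methoxymethoxy)phenyl]prop-2-en-1-one F6. HCl in methanol then removes the four MOM groups from F6 and closes ring C by loss of dimethylamine. This fallback comes back to the route at the target 16.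

Step 8. The amide acetal may O-methylate the acidic ring A phenols faster than the enaminone forms and closes. The fallback sets out from 13 and inserts C2 by orthoester condensation, with no methyl donor present. Heating 13 with HC(OEt)3 and catalytic 4-(dimethylamino)pyridine in DMF at about 110 °C should give 3-ethoxy-2-[5-(methoxymethoxy)-2,2-dimethyl-2H-chromen-8-yl]-1-(2,4,6-trihydroxyphenyl)prop-2-en-1-one F7. F7 closes by intramolecular oxa-Michael addition of an ortho phenol and loss of ethanol. The route is rejoined at 15.

**Further compounds**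

F1 | step 6 | dilithium dianion of 4-hydroxy-6-methyl-2H-pyran-2-one | [Li+].[Li+].[CH2-]C1=CC([O-])=CC(=O)O1
F2 | step 6 | 4-hydroxy-6-{3-[5-(methoxymethoxy)-2,2-dimethyl-2H-chromen-8-yl]-2-oxopropyl}-2H-pyran-2-one | O=C(Cc1ccc(OCOC)c2C=CC(C)(C)Oc12)CC1=CC(O)=CC(=O)O1
F3 | step 7 | 1,3,5-tris(methoxymethoxy)benzene | COCOc1cc(OCOC)cc(OCOC)c1
F4 | step 7 | 2,4,6-tris(methoxymethoxy)phenyllithium | [Li]c1c(OCOC)cc(OCOC)cc1OCOC
F5 | step 7 | 2-[5-(methoxymethoxy)-2,2-dimethyl-2H-chromen-8-yl]-1-[2,4,6-tris(methoxymethoxy)phenyl]ethanone | COCOc1cc(OCOC)c(C(=O)Cc2ccc(OCOC)c3C=CC(C)(C)Oc23)c(OCOC)c1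
F6 | step 7 | 3-(dimethylamino)-2-[5-(methoxymethoxy)-2,2-dimethyl-2H-chromen-8-yl]-1-[2,4,6-tris(methoxymethoxy)phenyl]prop-2-en-1-one | CN(C)C=C(C(=O)c1c(OCOC)cc(OCOC)cc1OCOC)c1ccc(OCOC)c2C=CC(C)(C)Oc12
F7 | step 8 | 3-ethoxy-2-[5-(methoxymethoxy)-2,2-dimethyl-2H-chromen-8-yl]-1-(2,4,6-trihydroxyphenyl)prop-2-en-1-one | CCOC=C(C(=O)c1c(O)cc(O)cc1O)c1ccc(OCOC)c2C=CC(C)(C)Oc12
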